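**Retrosynthetic overview**
- The strategy rests on the trans β-hydroxy carbonyl relation on the seven-membered ring (C1, C5–C10). The oxygen on C8 sits next to C7, and the carbinol carbon C11 on C7 can be carried as an ester. The ferulate (esterification) and the two C11 methyl groups (MeMgBr/CeCl3 on the ester) are therefore removed first.
- C7–C8 is then cut in the Reformatsky sense. This gives a monocyclic C7 α-bromo ester / C8 aldehyde on a (Z)-alkylidenecyclopentane. The five-membered ring (C1–C5) is present from the start and the seven-membered ring is closed last.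
- The Z tetrasubstituted C1=C10 alkene comes from 1,4-hydrogenation of a C2=C1–C10=C14 diene. The diene is made by Negishi coupling (C1–C10) of a kinetic C1 enol triflate.
- The cis C4/C5 pair comes from CBS reduction of the C1 ketone, followed by hydroxyl-directed hydrogenation of C4=C5. The cyclopentenone is assembled from cyclopentane-1,3-dione, methyl acrylate and methylzinc chloride.

Key step: step 14

Assumption: guaiane numbering is used for all intermediates (five-membered ring C1–C5, seven-membered ring C1 and C5–C10, C11 on C7, C14 on C10, C15 on C4). The α-bromo esters form as mixtures of C7 epimers and are drawn as the 7S epimer.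

**Step 1**
Reactants: 1 cyclopentane-1,3-dione; 2 methyl acrylate
Product: 3 methyl 3-(2-hydroxy-5-oxocyclopent-1-en-1-yl)propanoate (enol form of the 2-substituted 1,3-dione)
Conditions: NaOMe (1.0 equiv), MeOH, reflux; then 1 M HCl to pH 2
Reagents that add atoms: none
Why: Michael addition of the soft 1,3-dione enolate (C5) to the acrylate should bring in C6, C7 and C11 at once, and the product stays in the flask as its stabilised enolate salt, which holds back a second addition.

**Step 2**
Reactants: 3 methyl 3-(2-hydroxy-5-oxocyclopent-1-en-1-yl)propanoate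
Product: 4 methyl 3-[5-oxo-2-(trifluoromethylsulfonyloxy)cyclopent-1-en-1-yl]propanoate
Conditions: Tf2O, pyridine, CH2Cl2, −78 to 0 °C
Reagents that add atoms: triflic anhydride O=S(=O)(OS(=O)(=O)C(F)(F)F)C(F)(F)F
Why: O-sulfonylation of the vinylogous acid gives the vinylogous acyl triflate, and since C1 and C4 are still equivalent no regiochemical question arises.

**Step 3**
Reactants: 4 methyl 3-[5-oxo-2-(trifluoromethylsulfonyloxy)cyclopent-1-en-1-yl]propanoate
Product: 5 methyl 3-(2-methyl-5-oxocyclopent-1-en-1-yl)propanoate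
Conditions: MeZnCl (1.3 equiv), Pd(PPh3)4 (3 mol %), THF, 0 °C to rt
Reagents that add atoms: methylzinc chloride C[Zn]Cl
Why: Negishi coupling at the electron-poor alkenyl triflate should place the C15 methyl group on C4 while sparing the ester and the enone carbonyl, which a Grignard or lithium reagent would attack.

**Step 4**
Reactants: 5 methyl 3-(2-methyl-5-oxocyclopent-1-en-1-yl)propanoate
Product: 6 methyl 3-[(5S)-5-hydroxy-2-methylcyclopent-1-en-1-yl]propanoate (1S in guaiane numbering)
Conditions: (R)-2-methyl-CBS-oxazaborolidine (10 mol %), BH3·SMe2, THF, −20 °C; MeOH quench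
Reagents that add atoms: none
Why: In this Corey–Bakshi–Shibata reduction the fully substituted alkenyl arm (C5) acts as the large group and the C2 methylene as the small one, so the (R)-catalyst should give the 1S carbinol; this is the only reagent-controlled absolute stereocentre of the route, and the ester is inert to borane at this temperature.

**Step 5**
Reactants: 6 methyl 3-[(5S)-5-hydroxy-2-methylcyclopent-1-en-1-yl]propanoate
Product: 7 methyl 3-[(1S,2S,5S)-2-hydroxy-5-methylcyclopentyl]propanoate (C15 methyl and C6 chain cis to each other and trans to OH)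
Conditions: [Ir(cod)(PCy3)(py)]PF6 (5 mol %), H2 (10 bar), CH2Cl2, rt
Reagents that add atoms: none
Why: In this hydroxyl-directed homogeneous hydrogenation the C1 hydroxyl binds the cationic iridium centre, so both hydrogens add to the tetrasubstituted C4=C5 bond on the hydroxyl face; syn addition makes the methyl group and the chain cis, and the C1 configuration fixes 4S,5S.

**Step 6**
Reactants: 7 methyl 3-[(1S,2S,5S)-2-hydroxy-5-methylcyclopentyl]propanoate
Product: 8 methyl 3-[(1S,2S)-2-methyl-5-oxocyclopentyl]propanoate (cis)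
Conditions: Dess–Martin periodinane, NaHCO3, CH2Cl2, 0 °C
Reagents that add atoms: none
Why: Buffered Dess–Martin oxidation removes the spent C1 stereocentre without acid or base strong enough to epimerise the contra-thermodynamic cis centre C5 next to the new ketone.

**Step 7**
Reactants: 8 methyl 3-[(1S,2S)-2-methyl-5-oxocyclopentyl]propanoate
Product: 10 methyl 3-[(1S,5S)-5-methyl-2-(trifluoromethylsulfonyloxy)cyclopent-2-en-1-yl]propanoate, via lithium C1–C2 enolate 9 (not isolated)
Conditions: LiN(iPr)2 (1.05 equiv), THF, −78 °C, slow addition of 8; then N-(5-chloro-2-pyridyl)bis(trifluoromethanesulfonimide), −78 °C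
Reagents that add atoms: N-(5-chloro-2-pyridyl)bis(trifluoromethanesulfonimide) O=S(=O)(N(c1ccc(Cl)cn1)S(=O)(=O)C(F)(F)F)C(F)(F)F
Why: This is kinetic enolate formation with O-triflation: adding the ketone to a slight excess of the hindered amide removes a proton irreversibly from the unhindered C2 methylene, so C5 is never deprotonated and keeps its configuration, and the reactive pyridyl triflimide traps the enolate at −78 °C before it can attack the ester.

**Step 8**
Reactants: 11 3-bromobut-3-en-1-ol
Product: 12 [(3-bromobut-3-en-1-yl)oxy](tert-butyl)dimethylsilane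
Conditions: TBSCl, imidazole, CH2Cl2, rt
Reagents that add atoms: tert-butyldimethylsilyl chloride CC(C)(C)[Si](C)(C)Cl
Why: Imidazole-promoted silylation of the primary alcohol masks the future C8 oxygen through the organolithium and enolate steps.

**Step 9**
Reactants: 12 [(3-bromobut-3-en-1-yl)oxy](tert-butyl)dimethylsilane; 10 methyl 3-[(1S,5S)-5-methyl-2-(trifluoromethylsulfonyloxy)cyclopent-2-en-1-yl]propanoate
Product: 15 methyl 3-[(1S,5S)-2-[4-(tert-butyldimethylsilyloxy)but-1-en-2-yl]-5-methylcyclopent-2-en-1-yl]propanoate, via alkenyllithium 13 (not isolated), via alkenylzinc bromide 14 (not isolated)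
Conditions: 12 (1.3 equiv), t-BuLi (2.6 equiv), Et2O, −78 °C; ZnBr2, THF, −78 to 0 °C; then 10, Pd(PPh3)4 (5 mol %), THF, rt
Reagents that add atoms: none
Why: Bromine–lithium exchange, transmetalation to zinc and Negishi alkenyl–alkenyl coupling form C1–C10 and bring in C8, C9, C10 and C14, while the nearly neutral organozinc tolerates the ester and leaves the allylic C5 centre untouched.

**Step 10**
Reactants: 15 methyl 3-[(1S,5S)-2-[4-(tert-butyldimethylsilyloxy)but-1-en-2-yl]-5-methylcyclopent-2-en-1-yl]propanoate
Product: 16 methyl 3-[(1S,2Z,5S)-2-[4-(tert-butyldimethylsilyloxy)butan-2-ylidene]-5-methylcyclopentyl]propanoate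
Conditions: (η6-naphthalene)Cr(CO)3 (20 mol %), H2 (70 bar), acetone, 40 °C
Reagents that add atoms: none
Why: In arene chromium tricarbonyl catalysed 1,4-hydrogenation the diene can only react when bound η4 in its s-cis form, and hydrogen goes to the termini C2 and C14, so the new C1=C10 bond keeps C14 beside C2 and C9 beside C5 (Z); the isolated alkene formed, the ester and the silyl ether are not reduced by this catalyst.

**Step 11**
Reactants: 16 methyl 3-[(1S,2Z,5S)-2-[4-(tert-butyldimethylsilyloxy)butan-2-ylidene]-5-methylcyclopentyl]propanoate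
Product: 18 methyl 2-bromo-3-[(1S,2Z,5S)-2-[4-(tert-butyldimethylsilyloxy)butan-2-ylidene]-5-methylcyclopentyl]propanoate (C7 epimer mixture; 7S drawn), via lithium ester enolate 17 (not isolated)
Conditions: LiN(iPr)2 (1.1 equiv), THF, −78 °C; cannulation into BrCCl2CCl2Br (1.5 equiv), THF, −78 °C
Reagents that add atoms: 1,2-dibromo-1,1,2,2-tetrachloroethane ClC(Cl)(Br)C(Cl)(Cl)Br
Why: The ester enolate is brominated by halophilic attack on a donor that, unlike Br2 or NBS, does not add to the electron-rich C1=C10 bond; inverse addition limits proton exchange with the product, and the uncontrolled C7 centre is erased in step 14.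

**Step 12**
Reactants: 18 methyl 2-bromo-3-[(1S,2Z,5S)-2-[4-(tert-butyldimethylsilyloxy)butan-2-ylidene]-5-methylcyclopentyl]propanoate
Product: 19 methyl 2-bromo-3-[(1S,2Z,5S)-2-(4-hydroxybutan-2-ylidene)-5-methylcyclopentyl]propanoate (C7 epimer mixture; 7S drawn)
Conditions: HF·pyridine, pyridine, THF, 0 °C to rt
Reagents that add atoms: none
Why: Fluoride-mediated desilylation in a buffered, slightly acidic medium frees the primary alcohol without the basic alkoxide that could displace or eliminate the α-bromide.

**Step 13**
Reactants: 19 methyl 2-bromo-3-[(1S,2Z,5S)-2-(4-hydroxybutan-2-ylidene)-5-methylcyclopentyl]propanoate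
Product: 20 methyl 2-bromo-3-[(1S,2Z,5S)-5-methyl-2-(4-oxobutan-2-ylidene)cyclopentyl]propanoate (C7 epimer mixture; 7S drawn)
Conditions: Dess–Martin periodinane, NaHCO3, CH2Cl2, 0 °C; short filtration, used at once
Reagents that add atoms: none
Why: Buffered Dess–Martin oxidation releases the C8 aldehyde from an alcohol rather than by alkene cleavage, which would attack C1=C10 first, and its neutral conditions should keep the β,γ-unsaturated aldehyde from moving into conjugation.

**Step 14**
Reactants: 20 methyl 2-bromo-3-[(1S,2Z,5S)-5-methyl-2-(4-oxobutan-2-ylidene)cyclopentyl]propanoate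
Product: 22 methyl (3S,3aS,5S,6S)-6-hydroxy-3,8-dimethyl-1,2,3,3a,4,5,6,7-octahydroazulene-5-carboxylate (guaiane numbering 4S,5S,7S,8S; trans β-hydroxy ester), via samarium enolate 21 (not isolated)
Conditions: SmI2 (2.5 equiv, 0.1 M in THF), slow addition of 20 (final 0.005 M), −78 °C, then to −20 °C; aqueous work-up
Reagents that add atoms: none
Why: Divalent samarium cleaves the C7–Br bond by two single-electron transfers far faster than it touches an aldehyde without proton source or HMPA, and the trivalent samarium ester enolate 21 adds to the C8 aldehyde bound to the same oxophilic metal, which is the intramolecular samarium Reformatsky reaction known for medium-ring β-hydroxy carbonyl compounds. The one ring formed is the seven-membered carbocycle C1, C5–C10, closed by 7-exo-trig attack of C7 on the C8 carbonyl carbon with the oxygen left outside the ring. The step needs closure to win over enolate protonation, intermolecular aldol addition and migration of C1=C10 into conjugation: the Z-configured alkene places C9 next to C5 and locks C5, C1, C10 and C9 in one plane, slow addition at high dilution suppresses dimers, and the weakly basic enolate at −78 °C should leave the acidic C9 protons alone. C7 is controlled by C5, because in the chair-like forming ring the C5–C4 bond and the C7 ester both take pseudo-equatorial places, which puts H7 cis to H5 (7S). C8 is controlled by the samarium chelate between ester and aldehyde oxygen, in which the anti, diequatorial arrangement avoids an axial C–O bond (8S, trans to the ester). Both bromide epimers converge on 21, its geometry can adjust through the carbon-bound form, and the aldolate can reopen by retro-aldol reaction on warming, so the all-equatorial 7S,8S isomer should also be the product of equilibration.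

**Step 15**
Reactants: 22 methyl (3S,3aS,5S,6S)-6-hydroxy-3,8-dimethyl-1,2,3,3a,4,5,6,7-octahydroazulene-5-carboxylate
Product: 23 the C8 triethylsilyl ether of 22
Conditions: TESOTf, 2,6-lutidine, CH2Cl2, −78 °C
Reagents that add atoms: triethylsilyl triflate CC[Si](CC)(CC)OS(=O)(=O)C(F)(F)F
Why: Silylation with a silyl triflate and a hindered pyridine base caps the C8 hydroxyl at low temperature, so no metal aldolate that could undergo retro-aldol ring opening is present in the next step.

**Step 16**
Reactants: 23 the C8 triethylsilyl ether of 22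
Product: 25 (4S,5S,7S,8S)-8-(triethylsilyloxy)guai-1(10)-en-11-ol, via C11 methyl ketone 24 (not isolated)
Conditions: CeCl3 (anhydrous, 5 equiv), MeMgBr (5 equiv), THF, −78 to 0 °C; sat. aq. NH4Cl
Reagents that add atoms: methylmagnesium bromide C[Mg]Br
Why: Double organocerium addition to the ester builds the hydroxyisopropyl group (C12, C13), and the low basicity of the cerium reagent suppresses enolisation at C7 and with it epimerisation and β-elimination of the silyloxy group.

**Step 17**
Reactants: 25 (4S,5S,7S,8S)-8-(triethylsilyloxy)guai-1(10)-en-11-ol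
Product: 26 (4S,5S,7S,8S)-guai-1(10)-ene-8,11-diol
Conditions: HF·pyridine, pyridine, THF, 0 °C to rt
Reagents that add atoms: none
Why: Buffered fluoride desilylation removes the triethylsilyl group under conditions too mild to dehydrate the tertiary carbinol or move the tetrasubstituted alkene.

**Step 18**
Reactants: 27 ferulic acid
Product: 29 (E)-3-[4-(tert-butyldimethylsilyloxy)-3-methoxyphenyl]prop-2-enoic acid, via bis-silylated ferulate 28 (not isolated)
Conditions: TBSCl (2.5 equiv), imidazole, DMF, rt; then K2CO3, THF–MeOH–H2O, rt; 1 M HCl to pH 4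
Reagents that add atoms: tert-butyldimethylsilyl chloride CC(C)(C)[Si](C)(C)Cl
Why: Exhaustive silylation followed by selective hydrolysis of the far more labile silyl ester leaves the phenol masked and the acid free, with the E alkene unchanged.

**Step 19**
Reactants: 26 (4S,5S,7S,8S)-guai-1(10)-ene-8,11-diol; 29 (E)-3-[4-(tert-butyldimethylsilyloxy)-3-methoxyphenyl]prop-2-enoic acid
Product: 30 (4S,5S,7S,8S)-11-hydroxyguai-1(10)-en-8-yl (E)-3-[4-(tert-butyldimethylsilyloxy)-3-methoxyphenyl]prop-2-enoate
Conditions: EDC·HCl (1.5 equiv), DMAP (0.5 equiv), CH2Cl2, rt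
Reagents that add atoms: none
Why: Steglich-type esterification acylates the secondary C8 hydroxyl with retention, while the tertiary C11 hydroxyl is too hindered to react under these conditions.

**Step 20**
Reactants: 30 (4S,5S,7S,8S)-11-hydroxyguai-1(10)-en-8-yl (E)-3-[4-(tert-butyldimethylsilyloxy)-3-methoxyphenyl]prop-2-enoate
Product: 31 (4S,5S,7S,8S)-11-hydroxyguai-1(10)-en-8-yl (E)-ferulate, CNP0241038.1
Conditions: TBAF (1.1 equiv), AcOH (1.2 equiv), THF, 0 °C
Reagents that add atoms: none
Why: Acetic acid buffered fluoride cleaves the aryl silyl ether rapidly, and the buffer keeps the phenoxide from attacking the cinnamate ester.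

**Compound list**
1 | cyclopentane-1,3-dione | O=C1CCC(=O)C1 | starting material
2 | methyl acrylate | C=CC(=O)OC | starting material
3 | methyl 3-(2-hydroxy-5-oxocyclopent-1-en-1-yl)propanoate | COC(=O)CCC1=C(O)CCC1=O | intermediate
4 | methyl 3-[5-oxo-2-(trifluoromethylsulfonyloxy)cyclopent-1-en-1-yl]propanoate | COC(=O)CCC1=C(OS(=O)(=O)C(F)(F)F)CCC1=O | intermediate
5 | methyl 3-(2-methyl-5-oxocyclopent-1-en-1-yl)propanoate | COC(=O)CCC1=C(C)CCC1=O | intermediate
6 | methyl 3-[(5S)-5-hydroxy-2-methylcyclopent-1-en-1-yl]propanoate | O[C@H]1CCC(C)=C1CCC(=O)OC | intermediate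
7 | methyl 3-[(1S,2S,5S)-2-hydroxy-5-methylcyclopentyl]propanoate | O[C@H]1CC[C@H](C)[C@@H]1CCC(=O)OC | intermediate
8 | methyl 3-[(1S,2S)-2-methyl-5-oxocyclopentyl]propanoate | O=C1CC[C@H](C)[C@@H]1CCC(=O)OC | intermediate
9 | lithium C1–C2 enolate of 8 (not isolated) | [Li]OC1=CC[C@H](C)[C@@H]1CCC(=O)OC | intermediate
10 | methyl 3-[(1S,5S)-5-methyl-2-(trifluoromethylsulfonyloxy)cyclopent-2-en-1-yl]propanoate | O=S(=O)(OC1=CC[C@H](C)[C@@H]1CCC(=O)OC)C(F)(F)F | intermediate
11 | 3-bromobut-3-en-1-ol | C=C(Br)CCO | starting material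
12 | [(3-bromobut-3-en-1-yl)oxy](tert-butyl)dimethylsilane | C=C(Br)CCO[Si](C)(C)C(C)(C)C | intermediate
13 | [4-(tert-butyldimethylsilyloxy)but-1-en-2-yl]lithium (not isolated) | [Li]C(=C)CCO[Si](C)(C)C(C)(C)C | intermediate
14 | [4-(tert-butyldimethylsilyloxy)but-1-en-2-yl]zinc bromide (not isolated) | Br[Zn]C(=C)CCO[Si](C)(C)C(C)(C)C | intermediate
15 | methyl 3-[(1S,5S)-2-[4-(tert-butyldimethylsilyloxy)but-1-en-2-yl]-5-methylcyclopent-2-en-1-yl]propanoate | C=C(CCO[Si](C)(C)C(C)(C)C)C1=CC[C@H](C)[C@@H]1CCC(=O)OC | intermediate
16 | methyl 3-[(1S,2Z,5S)-2-[4-(tert-butyldimethylsilyloxy)butan-2-ylidene]-5-methylcyclopentyl]propanoate | CC(C)(C)[Si](C)(C)OCC/C(C)=C1/CC[C@H](C)[C@@H]1CCC(=O)OC | intermediate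
17 | lithium ester enolate of 16 (not isolated) | CC(C)(C)[Si](C)(C)OCC/C(C)=C1/CC[C@H](C)[C@@H]1CC=C(OC)O[Li] | intermediate
18 | methyl 2-bromo-3-[(1S,2Z,5S)-2-[4-(tert-butyldimethylsilyloxy)butan-2-ylidene]-5-methylcyclopentyl]propanoate (both C7 epimers; 7S drawn) | CC(C)(C)[Si](C)(C)OCC/C(C)=C1/CC[C@H](C)[C@@H]1C[C@H](Br)C(=O)OC | intermediate
19 | methyl 2-bromo-3-[(1S,2Z,5S)-2-(4-hydroxybutan-2-ylidene)-5-methylcyclopentyl]propanoate (both C7 epimers; 7S drawn) | OCC/C(C)=C1/CC[C@H](C)[C@@H]1C[C@H](Br)C(=O)OC | intermediate
20 | methyl 2-bromo-3-[(1S,2Z,5S)-5-methyl-2-(4-oxobutan-2-ylidene)cyclopentyl]propanoate (both C7 epimers; 7S drawn; key-step precursor) | O=CC/C(C)=C1/CC[C@H](C)[C@@H]1C[C@H](Br)C(=O)OC | intermediate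
21 | diiodosamarium ester enolate of the debrominated aldehyde (not isolated) | O=CC/C(C)=C1/CC[C@H](C)[C@@H]1CC=C(OC)O[Sm](I)I | intermediate
22 | methyl (3S,3aS,5S,6S)-6-hydroxy-3,8-dimethyl-1,2,3,3a,4,5,6,7-octahydroazulene-5-carboxylate (key-step product) | O[C@H]1CC(C)=C2CC[C@H](C)[C@@H]2C[C@@H]1C(=O)OC | intermediate
23 | C8 triethylsilyl ether of 22 | CC[Si](CC)(CC)O[C@H]1CC(C)=C2CC[C@H](C)[C@@H]2C[C@@H]1C(=O)OC | intermediate
24 | C11 methyl ketone from the first methyl addition (not isolated) | CC[Si](CC)(CC)O[C@H]1CC(C)=C2CC[C@H](C)[C@@H]2C[C@@H]1C(C)=O | intermediate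
25 | (4S,5S,7S,8S)-8-(triethylsilyloxy)guai-1(10)-en-11-ol | CC[Si](CC)(CC)O[C@H]1CC(C)=C2CC[C@H](C)[C@@H]2C[C@@H]1C(C)(C)O | intermediate
26 | (4S,5S,7S,8S)-guai-1(10)-ene-8,11-diol | O[C@H]1CC(C)=C2CC[C@H](C)[C@@H]2C[C@@H]1C(C)(C)O | intermediate
27 | ferulic acid | COc1cc(/C=C/C(=O)O)ccc1O | starting material
28 | tert-butyldimethylsilyl (E)-3-[4-(tert-butyldimethylsilyloxy)-3-methoxyphenyl]prop-2-enoate (not isolated) | COc1cc(/C=C/C(=O)O[Si](C)(C)C(C)(C)C)ccc1O[Si](C)(C)C(C)(C)C | intermediate
29 | (E)-3-[4-(tert-butyldimethylsilyloxy)-3-methoxyphenyl]prop-2-enoic acid | COc1cc(/C=C/C(=O)O)ccc1O[Si](C)(C)C(C)(C)C | intermediate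
30 | (4S,5S,7S,8S)-11-hydroxyguai-1(10)-en-8-yl (E)-3-[4-(tert-butyldimethylsilyloxy)-3-methoxyphenyl]prop-2-enoate | COc1cc(/C=C/C(=O)O[C@H]2CC(C)=C3CC[C@H](C)[C@@H]3C[C@@H]2C(C)(C)O)ccc1O[Si](C)(C)C(C)(C)C | intermediate
31 | (4S,5S,7S,8S)-11-hydroxyguai-1(10)-en-8-yl (E)-ferulate, CNP0241038.1 | COc1cc(/C=C/C(=O)O[C@H]2CC(C)=C3CC[C@H](C)[C@@H]3C[C@@H]2C(C)(C)O)ccc1O | target

**Total step count:** 20. **Longest linear sequence:** 18 steps (steps 1–7, 9–17, 19, 20).

**Steps most likely to fail**

**Step 14.**
- What may go wrong: the geometry of the samarium enolate is not fixed by the way it is made. If the aldolate does not equilibrate before quenching, control at C7 and C8 erodes.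
- Fallback: it sets out from 22 obtained as a mixture of C7/C8 diastereomers and replaces substrate control by catalyst control.
- Dess–Martin oxidation should give the β-keto ester methyl (3S,3aS)-3,8-dimethyl-6-oxo-1,2,3,3a,4,5,6,7-octahydroazulene-5-carboxylate F1. In F1, C8 is planar and C7 epimerises freely through the enol.
- F1 is then hydrogenated with [RuCl(C6H6)((S)-binap)]Cl under H2 (100 bar) in CH2Cl2 at 50 °C. This is a Noyori hydrogenation with dynamic kinetic resolution, known to convert 2-alkoxycarbonylcycloalkanones with five- to seven-membered rings into the trans hydroxy esters.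
- It should set 7S,8S and leave the tetrasubstituted alkene alone. The route is rejoined at 22.

**Step 10.**
- What may go wrong: the crowded 2,3-disubstituted open-chain diene may enter the s-cis η4 complex too slowly, so the hydrogenation stalls while the catalyst decays.
- Fallback: it sets out from 15 and postpones the 1,4-hydrogenation until the seven-membered ring exists. C1–C10 is then a ring bond, the diene is held cisoid, and no alkene geometry has to be chosen.
- Compound 15 is deprotonated to its lithium ester enolate F2 and brominated as in step 11 to the diene bromo ester silyl ether F3.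
- F3 is desilylated as in step 12 to the diene bromo ester alcohol F4 and oxidised as in step 13 to the diene bromo ester aldehyde F5.
- SmI2 under the conditions of step 14 should convert F5, through the diene samarium enolate F6, into the bicyclic dienyl hydroxy ester F7.
- (η6-naphthalene)Cr(CO)3 and H2 then add hydrogen to C2 and C14 of F7. The route is rejoined at 22.

**Step 7.**
- What may go wrong: proton exchange between enolate 9 and unreacted 8 would epimerise C5 to the more stable trans ketone, or lead to the C1=C5 regioisomeric triflate.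
- Fallback: it sets out from 8 and 13 and avoids ketone enolates altogether.
- Alkenyllithium 13 is transmetalated with CeCl3 at −78 °C to the alkenylcerium dichloride F8. This almost non-basic reagent should add to the ketone of 8 faster than to the ester, from the face opposite to the C6 chain and the C15 methyl group.
- After a quench at −78 °C this gives the (1R)-tertiary allylic alcohol F9.
- Burgess dehydration is a syn elimination. The hydroxyl of F9 is trans to H5 but has a cis hydrogen on C2, so water should be lost towards C2 only. The route is rejoined at 15, replacing steps 7 and 9.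

**Further compounds**
F1 | step 14 | methyl (3S,3aS)-3,8-dimethyl-6-oxo-1,2,3,3a,4,5,6,7-octahydroazulene-5-carboxylate (C7 labile) | O=C1CC(C)=C2CC[C@H](C)[C@@H]2CC1C(=O)OC
F2 | step 10 | lithium ester enolate of 15 | C=C(CCO[Si](C)(C)C(C)(C)C)C1=CC[C@H](C)[C@@H]1CC=C(OC)O[Li]
F3 | step 10 | methyl 2-bromo-3-[(1S,5S)-2-[4-(tert-butyldimethylsilyloxy)but-1-en-2-yl]-5-methylcyclopent-2-en-1-yl]propanoate (both C7 epimers; 7S drawn) | C=C(CCO[Si](C)(C)C(C)(C)C)C1=CC[C@H](C)[C@@H]1C[C@H](Br)C(=O)OC
F4 | step 10 | methyl 2-bromo-3-[(1S,5S)-2-(4-hydroxybut-1-en-2-yl)-5-methylcyclopent-2-en-1-yl]propanoate (both C7 epimers; 7S drawn) | C=C(CCO)C1=CC[C@H](C)[C@@H]1C[C@H](Br)C(=O)OC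
F5 | step 10 | methyl 2-bromo-3-[(1S,5S)-5-methyl-2-(4-oxobut-1-en-2-yl)cyclopent-2-en-1-yl]propanoate (both C7 epimers; 7S drawn) | C=C(CC=O)C1=CC[C@H](C)[C@@H]1C[C@H](Br)C(=O)OC
F6 | step 10 | diiodosamarium ester enolate from F5 | C=C(CC=O)C1=CC[C@H](C)[C@@H]1CC=C(OC)O[Sm](I)I
F7 | step 10 | methyl (3S,3aS,5S,6S)-6-hydroxy-3-methyl-8-methylidene-2,3,3a,4,5,6,7,8-octahydroazulene-5-carboxylate | O[C@H]1CC(=C)C2=CC[C@H](C)[C@@H]2C[C@@H]1C(=O)OC
F8 | step 7 | [4-(tert-butyldimethylsilyloxy)but-1-en-2-yl]cerium dichloride | Cl[Ce](Cl)C(=C)CCO[Si](C)(C)C(C)(C)C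
F9 | step 7 | methyl 3-[(1S,2R,5S)-2-[4-(tert-butyldimethylsilyloxy)but-1-en-2-yl]-2-hydroxy-5-methylcyclopentyl]propanoate | C=C(CCO[Si](C)(C)C(C)(C)C)[C@@]1(O)CC[C@H](C)[C@@H]1CCC(=O)OC
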